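# Betaethrin E: route proposal built on an aryne / phenoxide / CO2 three-component union

## Analysis of the target

Betaethrin E (25) is an achiral diaryl ether: two benzene rings are joined through one oxygen, and there is no stereocentre and no further ring to close. Ring A is numbered C1 (CH2O–palmitoyl), C3 (OMe), C5 (OH) and C6 (ether oxygen); ring B is a methyl benzoate numbered C1' (ether oxygen), C3' (CH3), C5' (OH) and C6' (CO2Me). The ether oxygen is crowded, because both ortho positions on ring A (C1, C5) and one on ring B (C6') are substituted, so a conventional aryl–oxygen coupling is the slow point of any route. Three groups restrict the late chemistry. The free C5 hydroxyl lies next to the ether oxygen while C1' is activated by the ortho ester, so base can move ring B from the C6 oxygen to the C5 oxygen (Smiles rearrangement). The palmitate is a 2-aryloxybenzyl ester: hydrogenolysis cleaves it, and strong Lewis acids ionise it, with C2' of ring B (para to the C5' oxygen) placed for a six-membered Friedel–Crafts closure. The C3 methyl ether must survive while the C5 and C5' oxygens are unmasked. The strategy rests on ring B: the ether oxygen on C1' and the carboxyl carbon on C6' sit on adjacent carbons with the C5' oxygen on the next one, the nucleophile–electrophile–alkoxy pattern that a 3-alkoxyaryne accepts across its triple bond.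

## Retrosynthetic reasoning

**25 from 24.** The last operation only unmasks the C5 and C5' hydroxyls. Because the final conditions may be neither basic, reductive nor strongly Lewis acidic, both oxygens are carried as methoxymethyl acetals in 24 and released together by dilute protic acid. This is why the C5' oxygen is not carried as a methyl ether.

**24 from 22 and 23.** The acyl C–O bond of the benzylic ester is cut. The long chain and the labile benzylic ester enter late, by acylation with palmitoyl chloride 23 at a stage where the primary alcohol of 22 is the only free hydroxyl, so no chemoselectivity is asked for.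

**22 from 21, and 21 from 20.** The primary alcohol is masked as a bulky silyl ether, and the methyl ester is traced back to the free acid 20. The hindered 2,6-disubstituted carboxyl group is esterified at oxygen, not at the carbonyl carbon.

**20 from 7, 14 and 15 (key disconnection).** Two bonds at neighbouring ring B carbons are cut together: O–C1' and C6'–CO2. Cutting the ether bond alone would leave a coupling between a doubly ortho-substituted phenol and an ortho-substituted benzoate. Cutting both bonds turns ring B into aryne 17, released from silyl triflate 14. The C5' alkoxy group beside the triple bond fixes the polarity: the phenoxide 16 of phenol 7 adds at C1', and the resulting aryl anion 18 at C6' takes up carbon dioxide 15. The gain is convergence, a ring B bought as an aromatic compound, and an ester carbon that comes from 15. The forward reaction has to supply a proton-free medium and a clean regiochemical outcome.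

**7 from 6, 5, 4, 2 and 1.** The silyl ether is removed, and the benzylic alcohol 6 is traced to aldehyde 5. The C1–CHO bond of 5 is cut at the only free position ortho to the phenol of 4. Phenol 4 comes from aldehyde 2 by exchange of the formyl carbon for oxygen. This exchange is what differentiates the two adjacent oxygens of ring A without any selectivity problem: the hydroxyl of commercial aldehyde 1 becomes the protected C5 oxygen, and its formyl carbon becomes the free C6 oxygen.

**14 from 13, 12, 10, 9 and 8.** The triflate is traced to silylphenol 13. The C–Si bond of 12 is cut at the carbon between the two oxygens, the site that a directed metalation of carbamate 10 reaches through aryllithium 11. The carbamate is both directing group and latent phenol, and 10 comes from the mono-acetal 9 of the symmetrical diol 8.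

## Alternatives that were turned down

**Alternative 1: ring A from a cyclohexanedione (Michael–Claisen annulation).** Ring A is taken apart at C1–C2 and C3–C4 into the open-chain α-aryloxy enone A2, which already carries ring B on oxygen, and dimethyl malonate A3. In the forward direction A3 adds to the β-carbon of A2, and the methyl ketone enolate then closes onto a malonate ester to give dione A1.
- For: both condensations are textbook reactions. The crowded ether bond never has to be made between two arenes, since the C–O bond is set earlier by alkylating an unhindered ring B phenol. On this point the alternative is stronger than the chosen plan.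
- Against: A1 is at the wrong oxidation level and carries an extra ester and three stereocentres that must all be erased. Decarboxylation and dehydrogenation to the resorcinol are needed, followed by methylation of the C3 hydroxyl in the presence of the C5 hydroxyl, two phenols that differ only in their surroundings. The aromatisation also unveils the C5 phenol beside the ether oxygen under the basic or oxidising conditions that invite Smiles migration.
- Comparison: the chosen plan starts from aromatic rings in which C3 and C5 are already differentiated and needs no redox corrections. It pays for this with an untested key step.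

**Alternative 2: ring A by Danheiser benzannulation.** Ring A is divided into the α-diazo enone A5 (C5, C6, C1, C2, with the ring B ether on the enone β-carbon) and methoxyacetylene A6 (C3, C4). Photochemical Wolff rearrangement of A5, cycloaddition with A6 and an electrocyclic opening–closing cascade would give phenol A4.
- For: the whole of ring A is assembled regiospecifically in one operation under neutral conditions. The alkyne places the C3 methoxyl and the C5 oxygen appears as a free phenol, so the two oxygens are told apart without protecting groups. This is more economical than the five steps spent on ring A in the chosen route.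
- Against: A5 is a sensitive, multi-step substrate that needs a diazo transfer onto a β-aryloxy enone. A6 is volatile and unstable. The last ring bond (C5–C6) has to form next to the bulky ring B substituent. A4 also emerges with the C5 phenol free, so the later desilylation and palmitoylation must be run with a free phenol beside the ether oxygen, which brings back both the Smiles problem and an O-acylation selectivity problem. The C5' methyl ether would still need a strong Lewis acid in the presence of the benzylic oxygen.
- Comparison: the chosen route is less elegant in ring construction, but it reaches its key-step partners by routine aromatic chemistry and keeps C5 masked to the last step.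

**Alternative 3: ring B from a 2-pyrone by Diels–Alder reaction and decarboxylation.** Ring B is cut at C3'–C4' and C5'–C6' into the 4-aryloxy-2-pyrone A8 and 1,1-dimethoxyethene A9. An inverse-demand cycloaddition across the pyrone diene, decarboxylative loss of the lactone bridge and elimination of one methoxyl would give benzoate A7.
- For: every stage has precedent, and the ester on the pyrone dictates the regiochemistry. The crowded ether bond is made by addition–elimination of the phenol at the pyrone 4-position, a vinylogous acyl substitution that accepts hindered phenols. In reliability of the key step and of the C–O bond formation this alternative is stronger than the chosen one.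
- Against: the 4-aryloxy group donates into the pyrone and slows the cycloaddition. At the temperatures then required, the electron-rich ketene acetal or the liberated alcohol can displace the aryloxy group at this vinylogous ester position. The C5' oxygen necessarily emerges as a methyl ether, whose removal needs the strong Lewis acid that the 2-aryloxybenzyl system does not tolerate. The benzyl ether on ring A must be hydrogenolysed before the palmitate exists, which again leaves a free C5 phenol during acylation.
- Comparison: the chosen route buys ring B as an arene, forms both bonds at C1' and C6' in a single step, is shorter, and lets the C5' oxygen carry an acid-labile acetal so that the end game is one mild step. Its price is the risk concentrated in the key step.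

Key step: step 11

## Remarks on the chemistry

- Compounds 1, 8 and 23 are taken to be commercial.
- The C5' oxygen is carried as a methoxymethyl ether. A methyl ether there would need BCl3-type cleavage in the presence of the 2-aryloxybenzyl ester, which is open to ester cleavage and Friedel–Crafts closure onto C2'.
- The three-component step is run in THF with a hydride-generated potassium phenoxide. Acetonitrile, hydrogencarbonate or residual phenol would protonate the aryl anion before CO2 can trap it.
- The formyl-to-hydroxyl exchange on 2 is run with a peracid, because 2 has no free ortho or para hydroxyl for a classical Dakin oxidation.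

## Route

**Step 1**
Reactants: 1 2-hydroxy-4-methoxybenzaldehyde
Product: 2 4-methoxy-2-(methoxymethoxy)benzaldehyde
Conditions: MOMCl, i-Pr2NEt, CH2Cl2, 0 °C → rt
Reagents that add atoms: chloromethyl methyl ether (MOMCl), COCCl
Why: O-alkylation of the phenol by an α-chloro ether (acetal formation); the acetal masks the future C5 hydroxyl and tolerates all basic, reductive and fluoride steps up to the final acid treatment.

**Step 2**
Reactants: 2 4-methoxy-2-(methoxymethoxy)benzaldehyde
Product: 4 4-methoxy-2-(methoxymethoxy)phenol, via aryl formate 3 (not isolated)
Conditions: mCPBA, CH2Cl2, 0 °C → rt; then K2CO3, MeOH, rt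
Reagents that add atoms: 3-chloroperoxybenzoic acid (mCPBA), OOC(=O)c1cccc(Cl)c1
Why: Baeyer–Villiger oxidation of an electron-rich benzaldehyde (the Dakin outcome): the 2,4-dialkoxyaryl group migrates to oxygen and formate 3 is methanolysed, which turns the formyl carbon into the future C6 oxygen.

**Step 3**
Reactants: 4 4-methoxy-2-(methoxymethoxy)phenol
Product: 5 2-hydroxy-5-methoxy-3-(methoxymethoxy)benzaldehyde
Conditions: MgCl2, Et3N, (CH2O)n, MeCN, reflux
Reagents that add atoms: paraformaldehyde (as formaldehyde), C=O
Why: Magnesium-phenoxide-directed ortho-formylation (Casnati–Skattebøl formylation): formaldehyde is delivered inside the magnesium chelate to the only free position ortho to the phenol, and the hydroxymethyl intermediate is oxidised in the flask by a second formaldehyde.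

**Step 4**
Reactants: 5 2-hydroxy-5-methoxy-3-(methoxymethoxy)benzaldehyde
Product: 6 2-(hydroxymethyl)-4-methoxy-6-(methoxymethoxy)phenol
Conditions: NaBH4, MeOH, 0 °C
Reagents that add atoms: none
Why: Hydride reduction of the aldehyde to the benzylic alcohol; a neutral work-up avoids ionisation of the salicyl alcohol.

**Step 5**
Reactants: 6 2-(hydroxymethyl)-4-methoxy-6-(methoxymethoxy)phenol
Product: 7 4-methoxy-2-(methoxymethoxy)-6-{[(triisopropylsilyl)oxy]methyl}phenol
Conditions: TIPSCl (1.05 equiv), imidazole, DMF, 0 °C → rt
Reagents that add atoms: chlorotriisopropylsilane (TIPSCl), CC(C)[Si](Cl)(C(C)C)C(C)C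
Why: Chemoselective O-silylation: the bulky silyl chloride should take the primary alcohol and leave the hydrogen-bonded phenol flanked by two ortho substituents; the bulky triisopropylsilyl ether is chosen to resist fluoride and silyl transfer in step 11.

**Step 6**
Reactants: 8 5-methylbenzene-1,3-diol (orcinol)
Product: 9 3-(methoxymethoxy)-5-methylphenol
Conditions: MOMCl (1.0 equiv), K2CO3, acetone, 0 °C → rt
Reagents that add atoms: chloromethyl methyl ether (MOMCl), COCCl
Why: Statistical mono-O-alkylation of a symmetrical diol; unreacted diol and the bis-acetal are separable by polarity and the diol can be recycled.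

**Step 7**
Reactants: 9 3-(methoxymethoxy)-5-methylphenol
Product: 10 3-(methoxymethoxy)-5-methylphenyl N,N-diethylcarbamate
Conditions: ClCONEt2, K2CO3, MeCN, reflux
Reagents that add atoms: N,N-diethylcarbamoyl chloride, CCN(CC)C(=O)Cl
Why: O-Carbamoylation of the phenol installs a strong directing group for metalation that is also the latent triflate oxygen.

**Step 8**
Reactants: 10 3-(methoxymethoxy)-5-methylphenyl N,N-diethylcarbamate
Product: 12 3-(methoxymethoxy)-5-methyl-2-(trimethylsilyl)phenyl N,N-diethylcarbamate, via aryllithium 11 (not isolated)
Conditions: s-BuLi, TMEDA, THF, −78 °C; then TMSCl, −78 °C → rt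
Reagents that add atoms: chlorotrimethylsilane (TMSCl), C[Si](C)(C)Cl
Why: Directed ortho-metalation: the carbamate and the acetal oxygen cooperate, so lithiation should occur at the carbon between them; keeping 11 at −78 °C until it is silylated suppresses the anionic ortho-Fries shift.

**Step 9**
Reactants: 12 3-(methoxymethoxy)-5-methyl-2-(trimethylsilyl)phenyl N,N-diethylcarbamate
Product: 13 3-(methoxymethoxy)-5-methyl-2-(trimethylsilyl)phenol
Conditions: LiAlH4, THF, 0 °C → rt; then sat. aq. NH4Cl
Reagents that add atoms: none
Why: Hydride reduction of the aryl carbamate: addition at the carbonyl expels the aryloxide, while the aryl–silicon bond and the acetal are inert to LiAlH4.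

**Step 10**
Reactants: 13 3-(methoxymethoxy)-5-methyl-2-(trimethylsilyl)phenol
Product: 14 3-(methoxymethoxy)-5-methyl-2-(trimethylsilyl)phenyl trifluoromethanesulfonate
Conditions: PhNTf2, DBU, MeCN, rt
Reagents that add atoms: N-phenylbis(trifluoromethanesulfonimide) (PhNTf2), O=S(=O)(N(c1ccccc1)S(=O)(=O)C(F)(F)F)C(F)(F)F
Why: O-Sulfonylation of the ortho-silyl phenoxide with a mild triflyl donor; the amidine base does not attack silicon, so the C–Si bond needed for aryne release is kept.

**Step 11**
Reactants: 7 4-methoxy-2-(methoxymethoxy)-6-{[(triisopropylsilyl)oxy]methyl}phenol; 14 3-(methoxymethoxy)-5-methyl-2-(trimethylsilyl)phenyl trifluoromethanesulfonate; 15 carbon dioxide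
Product: 20 2-(methoxymethoxy)-6-[4-methoxy-2-(methoxymethoxy)-6-{[(triisopropylsilyl)oxy]methyl}phenoxy]-4-methylbenzoic acid, via potassium phenoxide 16 (not isolated), via aryne 17 (not isolated), via aryl anion 18 (not isolated), via potassium carboxylate 19 (not isolated)
Conditions: KH (1.0 equiv), THF, 0 °C → rt; then 18-crown-6, KF, CO2 (1 atm), slow addition of 14, THF, 0 °C → rt; then 1 M HCl to pH 4, 0 °C
Reagents that add atoms: none
Why: Proposed new method: fluoride attacks the trimethylsilyl group of 14 and triflate leaves to give aryne 17, whose triple bond is distorted by the inductively withdrawing C5' acetal oxygen so that phenoxide 16 should add at the remote carbon C1' and the charge of aryl anion 18 should develop at C6', between two C–O bonds. In THF, with a hydride-generated phenoxide, 18 meets no acid and should be intercepted by dissolved CO2 15 to give carboxylate 19, so that the O–C1' and C6'–CO2 bonds form in one operation; acidification gives 20, which base extraction separates from neutral by-products. The closest known reactions are the three-component couplings of arynes with nitrogen nucleophiles (amines, imines) and CO2 under KF/18-crown-6 in THF, and the fluoride-mediated O-arylation of hindered phenols with 2-silylaryl triflates; the new element is the pairing of an oxygen nucleophile with CO2 capture. No ring is closed and no stereocentre is formed. The selectivity required is regiochemical (oxygen at C1', carboxyl at C6'); it is secured by the alkoxy group next to the triple bond and reinforced by the bulk of the 2,6-disubstituted nucleophile, which avoids the carbon beside that group. The phenoxide binds CO2 reversibly as an aryl carbonate, and the step relies on the free phenoxide being the far better nucleophile under fast equilibration; the aryne is small and reactive enough to accept a phenoxide that would be too hindered for substitution at a haloarene. The triisopropylsilyl ether should resist fluoride at this temperature and is too hindered to transfer silicon to 18.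

**Step 12**
Reactants: 20 2-(methoxymethoxy)-6-[4-methoxy-2-(methoxymethoxy)-6-{[(triisopropylsilyl)oxy]methyl}phenoxy]-4-methylbenzoic acid
Product: 21 methyl 2-(methoxymethoxy)-6-[4-methoxy-2-(methoxymethoxy)-6-{[(triisopropylsilyl)oxy]methyl}phenoxy]-4-methylbenzoate
Conditions: MeI, K2CO3, DMF, rt
Reagents that add atoms: iodomethane, CI
Why: SN2 O-alkylation of the carboxylate; this avoids attack at the hindered 2,6-disubstituted carbonyl and the acid that a Fischer esterification would bring to the acetals.

**Step 13**
Reactants: 21 methyl 2-(methoxymethoxy)-6-[4-methoxy-2-(methoxymethoxy)-6-{[(triisopropylsilyl)oxy]methyl}phenoxy]-4-methylbenzoate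
Product: 22 methyl 2-[2-(hydroxymethyl)-4-methoxy-6-(methoxymethoxy)phenoxy]-6-(methoxymethoxy)-4-methylbenzoate
Conditions: HF·pyridine, pyridine, THF, 0 °C → rt
Reagents that add atoms: none
Why: Fluoride-driven cleavage of the primary silyl ether; the buffered reagent keeps the liberated alcohol protonated, so neither lactonisation onto the C6' ester nor aryl migration to the benzylic oxygen can start, and the aryl acetals and the ester are tolerated.

**Step 14**
Reactants: 22 methyl 2-[2-(hydroxymethyl)-4-methoxy-6-(methoxymethoxy)phenoxy]-6-(methoxymethoxy)-4-methylbenzoate; 23 hexadecanoyl chloride (palmitoyl chloride)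
Product: 24 methyl 2-{2-[(hexadecanoyloxy)methyl]-4-methoxy-6-(methoxymethoxy)phenoxy}-6-(methoxymethoxy)-4-methylbenzoate
Conditions: pyridine, DMAP (cat.), CH2Cl2, 0 °C → rt
Reagents that add atoms: none
Why: DMAP-catalysed acylation (nucleophilic acyl substitution) of the only free hydroxyl in the molecule, so no chemoselectivity is needed.

**Step 15**
Reactants: 24 methyl 2-{2-[(hexadecanoyloxy)methyl]-4-methoxy-6-(methoxymethoxy)phenoxy}-6-(methoxymethoxy)-4-methylbenzoate
Product: 25 Betaethrin E, methyl 2-{2-[(hexadecanoyloxy)methyl]-6-hydroxy-4-methoxyphenoxy}-6-hydroxy-4-methylbenzoate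
Conditions: 3 M aq. HCl, THF/i-PrOH, 45 °C
Reagents that add atoms: none
Why: Acid-catalysed hydrolysis of both aryl methoxymethyl acetals through oxocarbenium ions; dilute protic acid should neither ionise the benzylic ester nor cleave the C3 methyl ether or the methyl ester, no base is present to start a Smiles migration, and the alcohol cosolvent takes up the liberated formaldehyde as its acetal.

## Compound list

1 | 2-hydroxy-4-methoxybenzaldehyde | COc1ccc(C=O)c(O)c1 | starting material
2 | 4-methoxy-2-(methoxymethoxy)benzaldehyde | COCOc1cc(OC)ccc1C=O | intermediate
3 | 4-methoxy-2-(methoxymethoxy)phenyl formate (formed in the flask) | COCOc1cc(OC)ccc1OC=O | intermediate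
4 | 4-methoxy-2-(methoxymethoxy)phenol | COCOc1cc(OC)ccc1O | intermediate
5 | 2-hydroxy-5-methoxy-3-(methoxymethoxy)benzaldehyde | COCOc1cc(OC)cc(C=O)c1O | intermediate
6 | 2-(hydroxymethyl)-4-methoxy-6-(methoxymethoxy)phenol | COCOc1cc(OC)cc(CO)c1O | intermediate
7 | 4-methoxy-2-(methoxymethoxy)-6-{[(triisopropylsilyl)oxy]methyl}phenol | COCOc1cc(OC)cc(CO[Si](C(C)C)(C(C)C)C(C)C)c1O | intermediate
8 | 5-methylbenzene-1,3-diol (orcinol) | Cc1cc(O)cc(O)c1 | starting material
9 | 3-(methoxymethoxy)-5-methylphenol | COCOc1cc(C)cc(O)c1 | intermediate
10 | 3-(methoxymethoxy)-5-methylphenyl N,N-diethylcarbamate | CCN(CC)C(=O)Oc1cc(C)cc(OCOC)c1 | intermediate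
11 | 2-lithio-3-(methoxymethoxy)-5-methylphenyl N,N-diethylcarbamate (formed in the flask) | CCN(CC)C(=O)Oc1cc(C)cc(OCOC)c1[Li] | intermediate
12 | 3-(methoxymethoxy)-5-methyl-2-(trimethylsilyl)phenyl N,N-diethylcarbamate | CCN(CC)C(=O)Oc1cc(C)cc(OCOC)c1[Si](C)(C)C | intermediate
13 | 3-(methoxymethoxy)-5-methyl-2-(trimethylsilyl)phenol | COCOc1cc(C)cc(O)c1[Si](C)(C)C | intermediate
14 | 3-(methoxymethoxy)-5-methyl-2-(trimethylsilyl)phenyl trifluoromethanesulfonate | COCOc1cc(C)cc(OS(=O)(=O)C(F)(F)F)c1[Si](C)(C)C | intermediate
15 | carbon dioxide | O=C=O | starting material
16 | potassium 4-methoxy-2-(methoxymethoxy)-6-{[(triisopropylsilyl)oxy]methyl}phenoxide (formed in the flask) | COCOc1cc(OC)cc(CO[Si](C(C)C)(C(C)C)C(C)C)c1[O-].[K+] | intermediate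
17 | 3-(methoxymethoxy)-5-methylbenzyne, the 1,2-didehydrobenzene with the acetal oxygen next to the triple bond (formed in the flask) | COCOC1=CC(C)=CC#C1 | intermediate
18 | potassium 2-(methoxymethoxy)-6-[4-methoxy-2-(methoxymethoxy)-6-{[(triisopropylsilyl)oxy]methyl}phenoxy]-4-methylphenyl anion, charge on the carbon between the two oxygens (formed in the flask) | COCOC1=CC(C)=CC(Oc2c(OCOC)cc(OC)cc2CO[Si](C(C)C)(C(C)C)C(C)C)=[C-]1.[K+] | intermediate
19 | potassium 2-(methoxymethoxy)-6-[4-methoxy-2-(methoxymethoxy)-6-{[(triisopropylsilyl)oxy]methyl}phenoxy]-4-methylbenzoate (formed in the flask) | COCOc1cc(C)cc(Oc2c(OCOC)cc(OC)cc2CO[Si](C(C)C)(C(C)C)C(C)C)c1C(=O)[O-].[K+] | intermediate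
20 | 2-(methoxymethoxy)-6-[4-methoxy-2-(methoxymethoxy)-6-{[(triisopropylsilyl)oxy]methyl}phenoxy]-4-methylbenzoic acid | COCOc1cc(C)cc(Oc2c(OCOC)cc(OC)cc2CO[Si](C(C)C)(C(C)C)C(C)C)c1C(=O)O | intermediate
21 | methyl 2-(methoxymethoxy)-6-[4-methoxy-2-(methoxymethoxy)-6-{[(triisopropylsilyl)oxy]methyl}phenoxy]-4-methylbenzoate | COCOc1cc(C)cc(Oc2c(OCOC)cc(OC)cc2CO[Si](C(C)C)(C(C)C)C(C)C)c1C(=O)OC | intermediate
22 | methyl 2-[2-(hydroxymethyl)-4-methoxy-6-(methoxymethoxy)phenoxy]-6-(methoxymethoxy)-4-methylbenzoate | COCOc1cc(C)cc(Oc2c(OCOC)cc(OC)cc2CO)c1C(=O)OC | intermediate
23 | hexadecanoyl chloride (palmitoyl chloride) | CCCCCCCCCCCCCCCC(=O)Cl | starting material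
24 | methyl 2-{2-[(hexadecanoyloxy)methyl]-4-methoxy-6-(methoxymethoxy)phenoxy}-6-(methoxymethoxy)-4-methylbenzoate | CCCCCCCCCCCCCCCC(=O)OCc1cc(OC)cc(OCOC)c1Oc1cc(C)cc(OCOC)c1C(=O)OC | intermediate
25 | Betaethrin E, methyl 2-{2-[(hexadecanoyloxy)methyl]-6-hydroxy-4-methoxyphenoxy}-6-hydroxy-4-methylbenzoate | CCCCCCCCCCCCCCCC(=O)OCc1cc(OC)cc(O)c1Oc1cc(C)cc(O)c1C(=O)OC | target

## Step count and least certain steps

Total: 15 steps. Longest linear sequence: 10 steps (steps 1–5, then 11–15; the ring B branch, steps 6–10, is equally long).

**Step 11 (key step).** Several processes compete with carboxylation of 18: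
- protonation of 18 by any residual acid (moisture, unconsumed phenol), which gives the plain diaryl ether;
- storage of the nucleophile as its CO2 adduct, whose carbonate oxygen may then add to 17;
- transfer of the triflyl group from unreacted 14 to 18;
- a second arylation of carboxylate 19 by excess aryne;
- slow fluoride attack on the silyl ether.

Fallback, by known chemistry, from 7 back to 21: the ether bond is made by a copper-catalysed Ullmann coupling, and the carboxyl carbon is placed on ring B beforehand. Commercial 3-bromo-5-methylphenol F1 is converted with MOMCl and i-Pr2NEt into 1-bromo-3-(methoxymethoxy)-5-methylbenzene F2. F2 is lithiated between bromine and the acetal oxygen with LiN(i-Pr)2 in THF at −78 °C and quenched with ClCO2Me to give methyl 2-bromo-6-(methoxymethoxy)-4-methylbenzoate F3. F3 and phenol 7 are then coupled with CuI (copper iodide), picolinic acid and K3PO4 in DMSO at 90 °C. This should give ester 21 directly, where the route is rejoined at step 13.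

**Step 8.** The crowded aryllithium 11 may undergo the anionic ortho-Fries shift of the carbamoyl group before it is silylated, or silylation at the carbon between two oxygens may stay incomplete. The hindered carbamate may then also be reduced slowly in step 9.

Fallback from 8 back to 14, using halogen–lithium exchange in place of deprotonation: orcinol 8 is iodinated between the two hydroxyls (I2, NaHCO3, water, 0 °C) to give 2-iodo-5-methylbenzene-1,3-diol F4. One hydroxyl is protected (MOMCl, K2CO3, acetone) to give 2-iodo-3-(methoxymethoxy)-5-methylphenol F5. F5 is O-silylated with hexamethyldisilazane to give [2-iodo-3-(methoxymethoxy)-5-methylphenoxy]trimethylsilane F6. Treatment of F6 with n-BuLi in THF at −78 °C should cause iodine–lithium exchange and oxygen-to-carbon silyl migration (retro-Brook rearrangement), and the resulting phenoxide is trapped with Tf2O to give 14.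

**Step 3.** The neighbouring acetal oxygen may hold magnesium in a chelate that slows delivery of formaldehyde to the ortho carbon. The hydroxymethyl intermediate may also condense with a second phenol instead of being oxidised.

Fallback from 4 back to 5: ortho-bromination of phenol 4 (NBS, catalytic i-Pr2NH, CH2Cl2, 0 °C) should give 2-bromo-4-methoxy-6-(methoxymethoxy)phenol F7. Double deprotonation and exchange with n-BuLi (2.2 equiv, THF, −78 °C), followed by DMF and aqueous NH4Cl, then gives aldehyde 5.

**Step 15.** Prolonged acid treatment may partly hydrolyse or transesterify the benzylic palmitate, and formaldehyde released from the acetals may be captured by the electron-rich rings.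

Fallback from 22 back to 25, with deprotection before acylation: 22 is treated with 3 M aq. HCl in THF at 45 °C to give methyl 2-hydroxy-6-[2-hydroxy-6-(hydroxymethyl)-4-methoxyphenoxy]-4-methylbenzoate F8. The primary alcohol of F8 is then acylated under neutral conditions with vinyl palmitate and immobilised Candida antarctica lipase B in tert-butyl methyl ether at 40 °C. The enzyme acylates aliphatic hydroxyls and leaves phenols alone, so 25 should result without base and without exposure of the ester to acid.

## Further compounds

F1 | step 11 | 3-bromo-5-methylphenol | Cc1cc(O)cc(Br)c1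
F2 | step 11 | 1-bromo-3-(methoxymethoxy)-5-methylbenzene | COCOc1cc(C)cc(Br)c1
F3 | step 11 | methyl 2-bromo-6-(methoxymethoxy)-4-methylbenzoate | COCOc1cc(C)cc(Br)c1C(=O)OC
F4 | step 8 | 2-iodo-5-methylbenzene-1,3-diol | Cc1cc(O)c(I)c(O)c1
F5 | step 8 | 2-iodo-3-(methoxymethoxy)-5-methylphenol | COCOc1cc(C)cc(O)c1I
F6 | step 8 | [2-iodo-3-(methoxymethoxy)-5-methylphenoxy]trimethylsilane | COCOc1cc(C)cc(O[Si](C)(C)C)c1I
F7 | step 3 | 2-bromo-4-methoxy-6-(methoxymethoxy)phenol | COCOc1cc(OC)cc(Br)c1O
F8 | step 15 | methyl 2-hydroxy-6-[2-hydroxy-6-(hydroxymethyl)-4-methoxyphenoxy]-4-methylbenzoate | COC(=O)c1c(O)cc(C)cc1Oc1c(O)cc(OC)cc1CO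
A1 | alternative 1 | methyl 2-[(tert-butyldiphenylsilyloxy)methyl]-3-[3-methoxy-2-(methoxycarbonyl)-5-methylphenoxy]-4,6-dioxocyclohexane-1-carboxylate (racemic, all-trans isomer drawn) | COC(=O)[C@H]1C(=O)CC(=O)[C@@H](Oc2cc(C)cc(OC)c2C(=O)OC)[C@@H]1CO[Si](c1ccccc1)(c1ccccc1)C(C)(C)C
A2 | alternative 1 | methyl 2-{[5-(tert-butyldiphenylsilyloxy)-2-oxopent-3-en-3-yl]oxy}-6-methoxy-4-methylbenzoate | CC(=O)C(Oc1cc(C)cc(OC)c1C(=O)OC)=CCO[Si](c1ccccc1)(c1ccccc1)C(C)(C)C
A3 | alternative 1 | dimethyl malonate | COC(=O)CC(=O)OC
A4 | alternative 2 | methyl 2-{2-hydroxy-4-methoxy-6-[(tert-butyldimethylsilyloxy)methyl]phenoxy}-6-methoxy-4-methylbenzoate | COC(=O)c1c(OC)cc(C)cc1Oc1c(O)cc(OC)cc1CO[Si](C)(C)C(C)(C)C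
A5 | alternative 2 | methyl 2-{[4-diazo-2-{[(tert-butyldimethylsilyl)oxy]methyl}-3-oxobut-1-en-1-yl]oxy}-6-methoxy-4-methylbenzoate | [N-]=[N+]=CC(=O)C(CO[Si](C)(C)C(C)(C)C)=COc1cc(C)cc(OC)c1C(=O)OC
A6 | alternative 2 | methoxyacetylene (methoxyethyne) | COC#C
A7 | alternative 3 | methyl 2-{2-(benzyloxy)-6-[(tert-butyldimethylsilyloxy)methyl]-4-methoxyphenoxy}-6-methoxy-4-methylbenzoate | CC(C)(C)[Si](C)(C)OCc1cc(OC)cc(OCc2ccccc2)c1Oc1cc(C)cc(OC)c1C(=O)OC
A8 | alternative 3 | methyl 4-{2-(benzyloxy)-6-[(tert-butyldimethylsilyloxy)methyl]-4-methoxyphenoxy}-6-methyl-2-oxo-2H-pyran-3-carboxylate | COC(=O)C1=C(Oc2c(OCc3ccccc3)cc(OC)cc2CO[Si](C)(C)C(C)(C)C)C=C(C)OC1=O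
A9 | alternative 3 | 1,1-dimethoxyethene | COC(OC)=C
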